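**Retrosynthetic overview**

1. The two outer ArCH2–C bonds are cut first (double Mannich-base alkylation). This gives a fully blocked bis(aminomethyl) derivative of methylenebis(propionylphloroglucinol) and two molecules of propionylfilicinic acid; the C2 symmetry of the target lets one terminal building block serve twice.
2. The terminal ring is cut back to a four-membered ring: 3-ethoxy-4,4-dimethylcyclobutenone plus a methoxyalkyne that carries the propionyl chain at the alcohol oxidation level (two-carbon ring expansion by 4π opening, [2+2], 4π opening, 6π closure).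
3. Enabling feature: the quaternary C6(CH3)2 of the terminal ring, flanked by the C1 ketone and the C5 enol carbon, cannot enolize, so the annulation stops at the 2,4-dienone. The 1,3,5-oxygens map onto the cyclobutenone C=O (C1), the alkyne ether oxygen (C3) and the cyclobutenone ether oxygen (C5).
4. Ring order: cyclobutenone ring ([2+2] of dimethylketene and ethoxyacetylene), then the six-membered terminal ring (key step). The two aromatic rings are bought as flopropione and bridged with formaldehyde, and the last two CH2 bridges are closed in one operation.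

Key step: step 4

Remark (assumption): the target has no stereocentre and is drawn as one enol tautomer; all β-triketones are named and drawn in that tautomeric form. The carbinol centre carried through steps 2 to 5 is racemic and is erased in step 6.

**Route**

Step 1
Reactants: 1 isobutyryl chloride; 2 ethoxyacetylene
Product: 4 3-ethoxy-4,4-dimethylcyclobut-2-en-1-one, via dimethylketene 3 (not isolated)
Conditions: Et3N (1.2 equiv), Et2O, 0 °C → reflux
Reagents that add atoms: none
Why: Dehydrochlorination of 1 gives dimethylketene, which undergoes the thermal [2+2] ketene–alkoxyalkyne cycloaddition with the nucleophilic terminal carbon of 2 bonding to the ketene carbonyl carbon, so that the ethoxy group sits at C3 and the gem-dimethyl carbon at C4.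

Step 2
Reactants: 5 chloroacetaldehyde dimethyl acetal; 6 propanal
Product: 8 rac-1-methoxypent-1-yn-3-ol, via lithium methoxyacetylide 7 (not isolated)
Conditions: LiNEt2 (3.0 equiv), THF, 0 °C; then 6, −78 °C → 0 °C; H2O quench (kept basic)
Reagents that add atoms: none
Why: Twofold base-induced elimination of the chloroacetal gives the methoxyacetylide, whose 1,2-addition to the aldehyde gives the propargylic alcohol with a racemic carbinol centre that is removed later.

Step 3
Reactants: 8 rac-1-methoxypent-1-yn-3-ol
Product: 9 rac-tert-butyl[(1-methoxypent-1-yn-3-yl)oxy]dimethylsilane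
Conditions: TBSCl, imidazole, DMF, 0 °C → rt
Reagents that add atoms: tert-butyldimethylsilyl chloride, CC(C)(C)[Si](C)(C)Cl
Why: Standard silyl ether formation under non-acidic conditions masks the hydroxyl, which would trap the ketenes of step 4, and avoids Meyer–Schuster rearrangement of the alkynyl ether.

Step 4
Reactants: 4 3-ethoxy-4,4-dimethylcyclobut-2-en-1-one; 9 rac-tert-butyl[(1-methoxypent-1-yn-3-yl)oxy]dimethylsilane
Product: 13 rac-2-[1-(tert-butyldimethylsilyloxy)propyl]-5-ethoxy-3-methoxy-6,6-dimethylcyclohexa-2,4-dien-1-one, via vinylketene 10 (not isolated), via vinylcyclobutenone 11 (not isolated), via dienylketene 12 (not isolated)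
Conditions: 9 (1.3 equiv), PhMe (0.5 M), 120 °C, sealed tube
Reagents that add atoms: none
Why: Heating opens cyclobutenone 4 by reversible 4π-electrocyclic cleavage of its C1–C4 bond to vinylketene 10, whose ketene C=C adds the electron-rich alkynyl ether 9 in a [2+2] cycloaddition to give vinylcyclobutenone 11; a second 4π opening gives dienylketene 12, and 6π-electrocyclization re-forms the bond between the former C1 and C4 across the two inserted alkyne carbons, so that the four-membered ring of 4 is expanded by two atoms to the six-membered ring of 13. The closest known reaction type is the Danheiser annulation of cyclobutenones with heteroatom-substituted alkynes, together with the thermal reclosure of dienylketenes to 2,4-cyclohexadienones. The transient four-membered ring closes by [2+2] cycloaddition and the six-membered ring by thermal disrotatory 6π-electrocyclization. No stereocentre is created in the ring, since C6 carries two methyl groups, the ring stereocentre of 11 is lost on opening and the side-chain carbinol centre is carried racemic. The step needs the regiochemistry of the [2+2] event, secured by the methoxy donor that makes the silyloxypropyl-bearing alkyne carbon the nucleophile toward the ketene carbonyl carbon, and the dienylketene geometry in which the ketene carbon and the ethoxyvinyl carbon are cis on the central double bond (the 3E isomer of 12), which is reached because the opening of 11 is reversible while the 6π closure is not. The quaternary C6 cannot enolize, so the cascade ends at the dienone and not at a phenol.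

Step 5
Reactants: 13 rac-2-[1-(tert-butyldimethylsilyloxy)propyl]-5-ethoxy-3-methoxy-6,6-dimethylcyclohexa-2,4-dien-1-one
Product: 14 rac-5-ethoxy-2-(1-hydroxypropyl)-3-methoxy-6,6-dimethylcyclohexa-2,4-dien-1-one
Conditions: TBAF, AcOH (1:1), THF, 0 °C → rt
Reagents that add atoms: none
Why: Fluoride-mediated desilylation buffered with acetic acid removes the silyl group without touching the acid-labile enol ethers and leaves a Baylis–Hillman-type allylic alcohol.

Step 6
Reactants: 14 rac-5-ethoxy-2-(1-hydroxypropyl)-3-methoxy-6,6-dimethylcyclohexa-2,4-dien-1-one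
Product: 15 5-ethoxy-3-methoxy-6,6-dimethyl-2-propanoylcyclohexa-2,4-dien-1-one
Conditions: Dess–Martin periodinane, pyridine, CH2Cl2, 0 °C → rt
Reagents that add atoms: none
Why: Dess–Martin oxidation of the secondary allylic alcohol should give the propionyl ketone under mild buffered conditions and removes the only stereocentre of the series.

Step 7
Reactants: 15 5-ethoxy-3-methoxy-6,6-dimethyl-2-propanoylcyclohexa-2,4-dien-1-one
Product: 16 propionylfilicinic acid (3,5-dihydroxy-6,6-dimethyl-2-propanoylcyclohexa-2,4-dien-1-one)
Conditions: 2 M aq. HCl, THF, 40 °C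
Reagents that add atoms: water, O
Why: Acid hydrolysis of the vinylogous ester (C3–OMe) and of the dienol ether (C5–OEt) by protonation and addition–elimination of water releases the β-triketone, which rests as the enolized acid.

Step 8
Reactants: 17 flopropione (1-(2,4,6-trihydroxyphenyl)propan-1-one) (2 equivalents); 18 formaldehyde
Product: 19 bis(2,4,6-trihydroxy-3-propanoylphenyl)methane
Conditions: 17 (2.5 equiv), 37% aq. CH2O (1.0 equiv), 1% aq. KOH, 0 °C → rt; then 1 M HCl
Reagents that add atoms: none
Why: The classical formaldehyde condensation of acylphloroglucinols (hydroxymethylation of one molecule of 17, then Friedel–Crafts-type methylene bridging to a second molecule of 17 with loss of water) joins two flopropione units through the formaldehyde carbon, and the excess of cheap 17 should hold back further bridging.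

Step 9
Reactants: 19 bis(2,4,6-trihydroxy-3-propanoylphenyl)methane; 20 bis(dimethylamino)methane (2 equivalents)
Product: 22 bis{5-[(dimethylamino)methyl]-2,4,6-trihydroxy-3-propanoylphenyl}methane, via mono-Mannich base 21 (not isolated)
Conditions: 20 (2.4 equiv), 1,4-dioxane, rt → 50 °C
Reagents that add atoms: none
Why: Phenolic Mannich aminomethylation with the aminal takes place at the single free, doubly hydroxyl-activated position of each ring, each molecule of 20 delivering one CH2NMe2 group and releasing dimethylamine, and gives a core in which every aromatic carbon is blocked.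

Step 10
Reactants: 22 bis{5-[(dimethylamino)methyl]-2,4,6-trihydroxy-3-propanoylphenyl}methane; 16 propionylfilicinic acid (2 equivalents)
Product: 24 bis{5-[(2,6-dihydroxy-3,3-dimethyl-4-oxo-5-propanoylcyclohexa-1,5-dien-1-yl)methyl]-2,4,6-trihydroxy-3-propanoylphenyl}methane (target CNP0541376.0), via mono-adduct 23 (not isolated)
Conditions: 16 (2.2 equiv), 1,4-dioxane, 95 °C, N2 stream
Reagents that add atoms: none
Why: Two-directional Mannich-base alkylation (thermal loss of dimethylamine and conjugate C-alkylation by the C4–H of 16, the ortho-quinone-methide type of methylene bridging) is unambiguous because 22 has no free ring carbon and 16 has only one nucleophilic carbon.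

**Compound list**

1 | isobutyryl chloride | CC(C)C(=O)Cl | starting material
2 | ethoxyacetylene | C#COCC | starting material
3 | dimethylketene | CC(C)=C=O | intermediate (not isolated)
4 | 3-ethoxy-4,4-dimethylcyclobut-2-en-1-one | CCOC1=CC(=O)C1(C)C | intermediate
5 | chloroacetaldehyde dimethyl acetal (2-chloro-1,1-dimethoxyethane) | COC(CCl)OC | starting material
6 | propanal | CCC=O | starting material
7 | lithium methoxyacetylide | [Li]C#COC | intermediate (not isolated)
8 | rac-1-methoxypent-1-yn-3-ol | CCC(O)C#COC | intermediate
9 | rac-tert-butyl[(1-methoxypent-1-yn-3-yl)oxy]dimethylsilane | CCC(O[Si](C)(C)C(C)(C)C)C#COC | intermediate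
10 | 3-ethoxy-4-methylpenta-1,3-dien-1-one (vinylketene) | O=C=CC(OCC)=C(C)C | intermediate (not isolated)
11 | 2-[1-(tert-butyldimethylsilyloxy)propyl]-4-(1-ethoxy-2-methylprop-1-en-1-yl)-3-methoxycyclobut-2-en-1-one (mixture of racemic diastereomers) | O=C1C(C(CC)O[Si](C)(C)C(C)(C)C)=C(OC)C1C(OCC)=C(C)C | intermediate (not isolated)
12 | (3E)-2-[1-(tert-butyldimethylsilyloxy)propyl]-5-ethoxy-3-methoxy-6-methylhepta-1,3,5-trien-1-one (dienylketene, racemic) | O=C=C(C(CC)O[Si](C)(C)C(C)(C)C)/C(OC)=C\C(OCC)=C(C)C | intermediate (not isolated)
13 | rac-2-[1-(tert-butyldimethylsilyloxy)propyl]-5-ethoxy-3-methoxy-6,6-dimethylcyclohexa-2,4-dien-1-one | O=C1C(C(CC)O[Si](C)(C)C(C)(C)C)=C(OC)C=C(OCC)C1(C)C | intermediate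
14 | rac-5-ethoxy-2-(1-hydroxypropyl)-3-methoxy-6,6-dimethylcyclohexa-2,4-dien-1-one | O=C1C(C(O)CC)=C(OC)C=C(OCC)C1(C)C | intermediate
15 | 5-ethoxy-3-methoxy-6,6-dimethyl-2-propanoylcyclohexa-2,4-dien-1-one | O=C1C(C(=O)CC)=C(OC)C=C(OCC)C1(C)C | intermediate
16 | propionylfilicinic acid (3,5-dihydroxy-6,6-dimethyl-2-propanoylcyclohexa-2,4-dien-1-one) | CCC(=O)C1=C(O)C=C(O)C(C)(C)C1=O | intermediate
17 | flopropione (1-(2,4,6-trihydroxyphenyl)propan-1-one) | CCC(=O)c1c(O)cc(O)cc1O | starting material
18 | formaldehyde | C=O | starting material
19 | bis(2,4,6-trihydroxy-3-propanoylphenyl)methane | CCC(=O)c1c(O)cc(O)c(Cc2c(O)cc(O)c(C(=O)CC)c2O)c1O | intermediate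
20 | bis(dimethylamino)methane | CN(C)CN(C)C | starting material
21 | {5-[(dimethylamino)methyl]-2,4,6-trihydroxy-3-propanoylphenyl}(2,4,6-trihydroxy-3-propanoylphenyl)methane | CCC(=O)c1c(O)c(CN(C)C)c(O)c(Cc2c(O)cc(O)c(C(=O)CC)c2O)c1O | intermediate (not isolated)
22 | bis{5-[(dimethylamino)methyl]-2,4,6-trihydroxy-3-propanoylphenyl}methane | CCC(=O)c1c(O)c(CN(C)C)c(O)c(Cc2c(O)c(CN(C)C)c(O)c(C(=O)CC)c2O)c1O | intermediate
23 | {5-[(dimethylamino)methyl]-2,4,6-trihydroxy-3-propanoylphenyl}{5-[(2,6-dihydroxy-3,3-dimethyl-4-oxo-5-propanoylcyclohexa-1,5-dien-1-yl)methyl]-2,4,6-trihydroxy-3-propanoylphenyl}methane | CCC(=O)c1c(O)c(CN(C)C)c(O)c(Cc2c(O)c(CC3=C(O)C(C)(C)C(=O)C(C(=O)CC)=C3O)c(O)c(C(=O)CC)c2O)c1O | intermediate (not isolated)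
24 | bis{5-[(2,6-dihydroxy-3,3-dimethyl-4-oxo-5-propanoylcyclohexa-1,5-dien-1-yl)methyl]-2,4,6-trihydroxy-3-propanoylphenyl}methane (CNP0541376.0) | CCC(=O)C1=C(O)C(Cc2c(O)c(Cc3c(O)c(CC4=C(O)C(C)(C)C(=O)C(C(=O)CC)=C4O)c(O)c(C(=O)CC)c3O)c(O)c(C(=O)CC)c2O)=C(O)C(C)(C)C1=O | target

**Step count and risks**

Total steps: 10. Longest linear sequence: 7 steps (steps 2, 3, 4, 5, 6, 7, 10).

The three steps most likely to fail, in order of risk:

Step 4. The α-branched alkyne 9 may capture vinylketene 10 too slowly, so that a 1,5-hydrogen shift from a methyl group to the ketene carbon, or ketene dimerization, outruns the [2+2] event. The fallback carries no side chain through the cascade; it sets out from 4 (with 2) and returns to the route at 16. Cyclobutenone 4 is heated with a large excess of the unhindered ethoxyacetylene 2 (PhMe, sealed tube, 100 °C; the excess offsets slow thermal loss of ethylene from 2). The same annulation should run through 3-ethoxy-4-(1-ethoxy-2-methylprop-1-en-1-yl)cyclobut-2-en-1-one F1 and (3E)-3,5-diethoxy-6-methylhepta-1,3,5-trien-1-one F2, neither isolated, to 3,5-diethoxy-6,6-dimethylcyclohexa-2,4-dien-1-one F3. Hydrolysis (2 M aq. HCl, THF) should give filicinic acid F4, and Friedel–Crafts C-acylation with propionic anhydride and BF3·OEt2 should give 16.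

Step 10. The second alkylation may stall, and the liberated amine may start base-induced exchange of methylene bridges or divert the reactive methylene species to O-alkylation and cyclized chromene-type products. The fallback reverses the polarity; it sets out from 16 and 19 and returns to the route at 24. Acid 16 is aminomethylated with 20 (1,4-dioxane, rt) at its only nucleophilic carbon to give 4-[(dimethylamino)methyl]-3,5-dihydroxy-6,6-dimethyl-2-propanoylcyclohexa-2,4-dien-1-one F5, whose elimination needs no dearomatization and should occur at lower temperature. Two equivalents of F5 are then warmed with the unblocked core 19, in which each ring offers exactly one free position. The reaction should pass through {5-[(2,6-dihydroxy-3,3-dimethyl-4-oxo-5-propanoylcyclohexa-1,5-dien-1-yl)methyl]-2,4,6-trihydroxy-3-propanoylphenyl}(2,4,6-trihydroxy-3-propanoylphenyl)methane F6 to 24.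

Step 8. Free formaldehyde may go on to hydroxymethylate and bridge the product 19, leading to oligomers. The fallback replaces formaldehyde by a preformed one-carbon electrophile; it sets out from 17 and returns to the route at 19. Flopropione 17 in excess is treated with a limiting amount of 20 to give 1-{3-[(dimethylamino)methyl]-2,4,6-trihydroxyphenyl}propan-1-one F7. Heating F7 with a further excess of 17 (1,4-dioxane, 90 °C) should give 19 by elimination–addition, with unreacted 17 recovered.

**Further compounds**

F1 | step 4 | 3-ethoxy-4-(1-ethoxy-2-methylprop-1-en-1-yl)cyclobut-2-en-1-one (racemic, not isolated) | O=C1C=C(OCC)C1C(OCC)=C(C)C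
F2 | step 4 | (3E)-3,5-diethoxy-6-methylhepta-1,3,5-trien-1-one (not isolated) | O=C=C/C(OCC)=C\C(OCC)=C(C)C
F3 | step 4 | 3,5-diethoxy-6,6-dimethylcyclohexa-2,4-dien-1-one | O=C1C=C(OCC)C=C(OCC)C1(C)C
F4 | step 4 | filicinic acid (3,5-dihydroxy-6,6-dimethylcyclohexa-2,4-dien-1-one) | O=C1C=C(O)C=C(O)C1(C)C
F5 | step 10 | 4-[(dimethylamino)methyl]-3,5-dihydroxy-6,6-dimethyl-2-propanoylcyclohexa-2,4-dien-1-one | CCC(=O)C1=C(O)C(CN(C)C)=C(O)C(C)(C)C1=O
F6 | step 10 | {5-[(2,6-dihydroxy-3,3-dimethyl-4-oxo-5-propanoylcyclohexa-1,5-dien-1-yl)methyl]-2,4,6-trihydroxy-3-propanoylphenyl}(2,4,6-trihydroxy-3-propanoylphenyl)methane (not isolated) | CCC(=O)c1c(O)cc(O)c(Cc2c(O)c(CC3=C(O)C(C)(C)C(=O)C(C(=O)CC)=C3O)c(O)c(C(=O)CC)c2O)c1O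
F7 | step 8 | 1-{3-[(dimethylamino)methyl]-2,4,6-trihydroxyphenyl}propan-1-one | CCC(=O)c1c(O)cc(O)c(CN(C)C)c1O
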